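Amounts come first: each flask asks its free catalyst to turn over a given charge of substrate in a given time.

| flask | substrate | free catalyst | remark | time |
|---|---|---|---|---|
| south-east | 0.022 M | 20 µM | run made earlier |  |
| ash | 0.080 M | 12 µM |  | 5.0 min |
| elm | 0.010 M | 6.0 µM |  | 5.0 min |
| birch | 0.020 M | 20 µM |  | 5.0 min |
| maple | 0.010 M | 30 µM |  | 5.0 min |
| cedar | 0.040 M | 10 µM |  | 5.0 min |

south-east run (percent of the substrate charged)

| time / min | product / % | substrate / % |
|---|---|---|
| 0.250 | 9.3 | 89.6 |
| 0.833 | 31.6 | 69.4 |
| 1.33 | 47.6 | 53.1 |
| 2.00 | 64.0 | 37.6 |
| 3.00 | 82.3 | 17.7 |

(each reading ± 1 percentage point)

- no earlier run changes the charge of free catalyst; that part of a forecast is a guess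

- all flasks from highest to lowest amount of product, in percent of the substrate charged, at 5.0 min (ash / elm / birch / maple / cedar)
- the amount of product, in percent of the substrate charged of the flask you put first, at 5.0 min
- the amount of product, in percent of the substrate charged of the flask you put last, at 5.0 min

At 1.33 min the south-east run reads 47.6% product, so its catalyst has worked at about 394 /min. This reading is the mean turnover rate, or turnover frequency: product made per catalyst charged per minute, up to that reading. Dividing a flask's substrate by this rate times its catalyst gives a clearing time, and taking the rate as proportional to catalyst is a guess, since no earlier run changes that charge.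

Now turn the question round. On this reckoning, for ash to finish within 5.0 min its clearing time has to fall below that time, yet it is 16.9 min, which is 3.38 times the run. Maple stands on the other side, with 0.847 min. Between them lie birch at 2.54 min, elm at 4.23 min and cedar at 10.2 min. My reckoning therefore puts ash last, its clearing time being longer than the others, with about 29.5% product, and maple first, its clearing time being shorter than the others.

The forecast gives the same order, maple > birch > elm > cedar > ash, but with 99.9% and 46%, so its ash stands higher than mine. Its grounds are that “the order in substrate is below one, which suggests saturation”.

The flasks give maple > birch > elm > cedar > ash, with maple at 99.6% and ash at 37.7%.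

    catalyst intermediate B → free catalyst + product (k = 36.6 /s)
    substrate + free catalyst → catalyst intermediate A (k = 1570 /M/s)
    2 free catalyst ⇌ resting dimer (K = 84000 /M, k = 701 /M/s)
    catalyst intermediate A ⇌ catalyst intermediate B (K = 0.673, k = 24.8 /s)

At 5.00 min ash holds 65.8% of its catalyst as catalyst intermediate A and 22.2% as catalyst intermediate B, and that share of catalyst intermediate B releases product at 488 /min per catalyst charged, faster than the mean turnover rate read from the south-east run. The neighbour of maple charged with 1.2 × 10⁻⁵ M of free catalyst has a clearing time of 2.12 min, shorter than its 5.0 min, and it stands at 92.6% product with 7.3% of its substrate left.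

All runs stem from a simulated flask with made-up constants; scatter was added.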